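**Retrosynthetic overview**

1. The strategy rests on O1 of ring C, which joins the stereogenic carbinol carbon C2 (the carbon bearing ring B) to the aromatic carbon C8a of ring A. Cutting the aryl bond O1–C8a leaves the C2–O bond, and with it the configuration at C2, untouched.
2. Target 16 ⇐ bis-MOM flavanone 15 ⇐ (2S,4S)-flavan-4-ol 14 ⇐ [O1–C8a, palladium C–O coupling] (1S,3S)-diol aryl triflate 13.
3. 13 ⇐ anti reduction of aldol 12 ⇐ [C2–C3, reagent-controlled boron aldol, sets C2] ketone triflate 5 + aldehyde 9.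
4. 5 ⇐ 2,4,6-trihydroxyacetophenone 1 (C-prenylation, bis-MOM protection, triflation); 9 ⇐ Negishi coupling of aryl bromide 6 with the zinc reagent from bromide 7.
5. Ring order: rings A and B come from the starting arenes; ring C is the only ring made, in step 7.

Key step: step 7

Remark: flavanone numbering is used (O1, C2, C3, C4, C4a, C5–C8, C8a; ring A the fused arene, ring B the 2-aryl group, ring C the pyranone). 4-Bromo-2-methylbut-1-ene and both enantiomers of Ipc2BCl are taken as commercially available.

**Route**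

Step 1
Reactants: 1 2,4,6-trihydroxyacetophenone; 2 prenyl bromide (1-bromo-3-methylbut-2-ene)
Product: 3 1-[2,4,6-trihydroxy-3-(3-methylbut-2-enyl)phenyl]ethanone
Conditions: DBU, THF, 0 °C to rt
Reagents that add atoms: none
Why: C-alkylation of a phloroglucinol-type anion: the DBU salt of 1 is an enolate-like ambident nucleophile that takes the soft allylic bromide at ring carbon, and since C3 and C5 are equivalent only one mono-C-prenyl product can form, O-prenyl and bis-prenyl by-products being removed by chromatography.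

Step 2
Reactants: 3 1-[2,4,6-trihydroxy-3-(3-methylbut-2-enyl)phenyl]ethanone
Product: 4 1-[2-hydroxy-4,6-bis(methoxymethoxy)-3-(3-methylbut-2-enyl)phenyl]ethanone
Conditions: MOMCl (2.2 equiv), iPr2NEt, CH2Cl2, 0 °C to rt
Reagents that add atoms: chloromethyl methyl ether (MOMCl), COCCl
Why: Williamson-type O-alkylation: the para hydroxyl and the less hindered ortho hydroxyl should react, while the hydroxyl flanked by acetyl and prenyl and held in the hydrogen bond to C=O should stay free; the regiochemistry is to be proven by HMBC and NOE contacts and any 2,4-bis-ether isomer removed by chromatography.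

Step 3
Reactants: 4 1-[2-hydroxy-4,6-bis(methoxymethoxy)-3-(3-methylbut-2-enyl)phenyl]ethanone
Product: 5 2-acetyl-3,5-bis(methoxymethoxy)-6-(3-methylbut-2-enyl)phenyl trifluoromethanesulfonate
Conditions: Tf2O, pyridine, CH2Cl2, −20 to 0 °C
Reagents that add atoms: trifluoromethanesulfonic anhydride (Tf2O), O=S(=O)(OS(=O)(=O)C(F)(F)F)C(F)(F)F
Why: O-sulfonylation of a phenol: triflic anhydride with pyridine converts chelated ortho-acyl phenols to aryl triflates at low temperature, where the acetal ethers and the prenyl alkene should be untouched.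

Step 4
Reactants: 6 3-bromo-4-methoxybenzaldehyde; 7 4-bromo-2-methylbut-1-ene
Product: 9 4-methoxy-3-(3-methylbut-3-enyl)benzaldehyde, via alkylzinc bromide 8 (not isolated)
Conditions: 7, Zn dust, LiCl, THF, 50 °C; then 6, Pd(OAc)2 (2 mol %), SPhos (4 mol %), THF, rt to 40 °C
Reagents that add atoms: none
Why: Negishi cross-coupling: direct zinc insertion gives a primary alkylzinc bromide that does not add to the aldehyde in the absence of magnesium salts, and the electron-rich biaryl phosphine favours oxidative addition to the ortho-alkoxy aryl bromide and reductive elimination over beta-hydride elimination.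

Step 5
Reactants: 5 2-acetyl-3,5-bis(methoxymethoxy)-6-(3-methylbut-2-enyl)phenyl trifluoromethanesulfonate; 9 4-methoxy-3-(3-methylbut-3-enyl)benzaldehyde
Product: 12 2-[(3S)-3-hydroxy-3-[4-methoxy-3-(3-methylbut-3-enyl)phenyl]propanoyl]-3,5-bis(methoxymethoxy)-6-(3-methylbut-2-enyl)phenyl trifluoromethanesulfonate, via boron enolate 10 (not isolated), via boron aldolate 11 (not isolated)
Conditions: (+)-Ipc2BCl, Et3N, Et2O, 0 °C; then 9, −78 to −20 °C; then H2O2, MeOH, pH 7 buffer, 0 °C
Reagents that add atoms: none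
Why: Reagent-controlled boron aldol addition (Paterson-type): the chloroborane and Et3N give the methyl enol borinate, which adds to 9 through a cyclic six-membered transition state in which the isopinocampheyl groups differentiate the aldehyde faces; the (+)-reagent is expected to direct attack to the Si face and so set the future C2 as S, the sense to be confirmed by Mosher ester analysis of 12, with the (−)-reagent in reserve.

Step 6
Reactants: 12 2-[(3S)-3-hydroxy-3-[4-methoxy-3-(3-methylbut-3-enyl)phenyl]propanoyl]-3,5-bis(methoxymethoxy)-6-(3-methylbut-2-enyl)phenyl trifluoromethanesulfonate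
Product: 13 2-[(1S,3S)-1,3-dihydroxy-3-[4-methoxy-3-(3-methylbut-3-enyl)phenyl]propyl]-3,5-bis(methoxymethoxy)-6-(3-methylbut-2-enyl)phenyl trifluoromethanesulfonate
Conditions: Me4NBH(OAc)3, MeCN/AcOH (1:1), −30 to 0 °C
Reagents that add atoms: none
Why: Evans–Saksena reduction: the free hydroxyl displaces acetate on boron and hydride is delivered within the alkoxyborohydride through a chair transition state to give the 1,3-anti diol, here (1S,3S); the aryl triflate is inert to this mild hydride, and any syn isomer would converge in step 8, where this carbinol is oxidised.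

Step 7
Reactants: 13 2-[(1S,3S)-1,3-dihydroxy-3-[4-methoxy-3-(3-methylbut-3-enyl)phenyl]propyl]-3,5-bis(methoxymethoxy)-6-(3-methylbut-2-enyl)phenyl trifluoromethanesulfonate
Product: 14 (2S,4S)-2-[4-methoxy-3-(3-methylbut-3-enyl)phenyl]-5,7-bis(methoxymethoxy)-8-(3-methylbut-2-enyl)chroman-4-ol
Conditions: Pd(OAc)2 (5 mol %), 2-(di-tert-butylphosphino)-1,1'-binaphthyl (6 mol %), Cs2CO3 (1.5 equiv), toluene, 70 °C
Reagents that add atoms: none
Why: Pd(OAc)2 is reduced in the flask to zerovalent palladium carrying one bulky phosphine, which inserts into the C8a–OTf bond; the cationic arylpalladium species binds the C2 hydroxyl, Cs2CO3 removes its proton, and C–O reductive elimination from divalent palladium forms O1–C8a. The closest known reaction type is the intramolecular Buchwald–Hartwig etherification of aryl halides and sulfonates with secondary alcohols to give chromans. Ring C closes as a six-membered ring in the 6-exo sense at the ipso carbon, by reductive elimination from a seven-membered aryl(alkoxo)palladium chelate. No stereocentre is created: the C2–O bond made in step 5 is never broken, so C2 keeps its S configuration, and C4 is a spectator. The step needs the C2 hydroxyl to react and not the C4 hydroxyl, which ring size secures because the C4 oxygen could only close a four-membered ring, and it needs reductive elimination to outrun beta-hydride elimination of the benzylic alkoxide, which the di-tert-butylphosphine should secure. The weak, insoluble base keeps free alkoxide too scarce to attack sulfur of the triflate, and the diol oxidation level excludes retro-aldol cleavage and dehydration to the chalcone.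

Step 8
Reactants: 14 (2S,4S)-2-[4-methoxy-3-(3-methylbut-3-enyl)phenyl]-5,7-bis(methoxymethoxy)-8-(3-methylbut-2-enyl)chroman-4-ol
Product: 15 (2S)-2-[4-methoxy-3-(3-methylbut-3-enyl)phenyl]-5,7-bis(methoxymethoxy)-8-(3-methylbut-2-enyl)chroman-4-one
Conditions: Dess–Martin periodinane, NaHCO3, CH2Cl2, 0 °C to rt
Reagents that add atoms: none
Why: Dess–Martin oxidation of the secondary benzylic alcohol under buffered, non-basic conditions, which should spare both alkenes and the acetal ethers and avoid base-induced opening of the flavanone, so C2 is not disturbed.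

Step 9
Reactants: 15 (2S)-2-[4-methoxy-3-(3-methylbut-3-enyl)phenyl]-5,7-bis(methoxymethoxy)-8-(3-methylbut-2-enyl)chroman-4-one
Product: 16 (2S)-5,7-dihydroxy-2-[4-methoxy-3-(3-methylbut-3-enyl)phenyl]-8-(3-methylbut-2-enyl)chroman-4-one
Conditions: HCl (1 M in MeOH), rt
Reagents that add atoms: none
Why: Acid-catalysed acetal exchange: the 5-ether, activated by the peri carbonyl, and then the 7-ether are transferred to methanol as dimethoxymethane under dilute acid at room temperature, conditions under which prenylated flavanones are expected to survive without hydration of either alkene, chroman formation at the prenyl group or opening at C2.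

**Compound list**

1 | 2,4,6-trihydroxyacetophenone | CC(=O)c1c(O)cc(O)cc1O | starting material
2 | prenyl bromide | CC(C)=CCBr | starting material
3 | 1-[2,4,6-trihydroxy-3-(3-methylbut-2-enyl)phenyl]ethanone | CC(=O)c1c(O)cc(O)c(CC=C(C)C)c1O | intermediate
4 | 1-[2-hydroxy-4,6-bis(methoxymethoxy)-3-(3-methylbut-2-enyl)phenyl]ethanone | CC(=O)c1c(O)c(CC=C(C)C)c(OCOC)cc1OCOC | intermediate
5 | 2-acetyl-3,5-bis(methoxymethoxy)-6-(3-methylbut-2-enyl)phenyl trifluoromethanesulfonate | CC(=O)c1c(OS(=O)(=O)C(F)(F)F)c(CC=C(C)C)c(OCOC)cc1OCOC | intermediate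
6 | 3-bromo-4-methoxybenzaldehyde | COc1ccc(C=O)cc1Br | starting material
7 | 4-bromo-2-methylbut-1-ene | C=C(C)CCBr | starting material
8 | (3-methylbut-3-enyl)zinc bromide (not isolated) | C=C(C)CC[Zn]Br | intermediate
9 | 4-methoxy-3-(3-methylbut-3-enyl)benzaldehyde | COc1ccc(C=O)cc1CCC(C)=C | intermediate
10 | diisopinocampheylboron enolate of 5, from (+)-Ipc2BCl (not isolated) | C=C(OB([C@H]1C[C@H]2C[C@@H]([C@@H]1C)C2(C)C)[C@H]1C[C@H]2C[C@@H]([C@@H]1C)C2(C)C)c1c(OS(=O)(=O)C(F)(F)F)c(CC=C(C)C)c(OCOC)cc1OCOC | intermediate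
11 | diisopinocampheylborinate ester of aldol 12 (not isolated) | O=C(C[C@@H](c1ccc(OC)c(CCC(C)=C)c1)OB([C@H]1C[C@H]2C[C@@H]([C@@H]1C)C2(C)C)[C@H]1C[C@H]2C[C@@H]([C@@H]1C)C2(C)C)c1c(OS(=O)(=O)C(F)(F)F)c(CC=C(C)C)c(OCOC)cc1OCOC | intermediate
12 | 2-[(3S)-3-hydroxy-3-[4-methoxy-3-(3-methylbut-3-enyl)phenyl]propanoyl]-3,5-bis(methoxymethoxy)-6-(3-methylbut-2-enyl)phenyl trifluoromethanesulfonate | O=C(C[C@@H](c1ccc(OC)c(CCC(C)=C)c1)O)c1c(OS(=O)(=O)C(F)(F)F)c(CC=C(C)C)c(OCOC)cc1OCOC | intermediate
13 | 2-[(1S,3S)-1,3-dihydroxy-3-[4-methoxy-3-(3-methylbut-3-enyl)phenyl]propyl]-3,5-bis(methoxymethoxy)-6-(3-methylbut-2-enyl)phenyl trifluoromethanesulfonate (anti diol, key-step precursor) | O[C@@H](C[C@@H](c1ccc(OC)c(CCC(C)=C)c1)O)c1c(OS(=O)(=O)C(F)(F)F)c(CC=C(C)C)c(OCOC)cc1OCOC | intermediate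
14 | (2S,4S)-2-[4-methoxy-3-(3-methylbut-3-enyl)phenyl]-5,7-bis(methoxymethoxy)-8-(3-methylbut-2-enyl)chroman-4-ol (2,4-cis, key-step product) | O[C@H]1C[C@@H](c2ccc(OC)c(CCC(C)=C)c2)Oc2c(CC=C(C)C)c(OCOC)cc(OCOC)c12 | intermediate
15 | (2S)-2-[4-methoxy-3-(3-methylbut-3-enyl)phenyl]-5,7-bis(methoxymethoxy)-8-(3-methylbut-2-enyl)chroman-4-one | O=C1C[C@@H](c2ccc(OC)c(CCC(C)=C)c2)Oc2c(CC=C(C)C)c(OCOC)cc(OCOC)c12 | intermediate
16 | (2S)-5,7-dihydroxy-2-[4-methoxy-3-(3-methylbut-3-enyl)phenyl]-8-(3-methylbut-2-enyl)chroman-4-one (CNP0286775.1) | C=C(C)CCc1cc([C@@H]2CC(=O)c3c(O)cc(O)c(CC=C(C)C)c3O2)ccc1OC | target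

**Step count and risks**

Total step count: 9. Longest linear sequence: 8 steps (steps 1, 2, 3, 5, 6, 7, 8, 9 from compound 1); step 4 is the one-step side branch to aldehyde 9.

The three steps most likely to fail, in order of risk:

Step 7 (ring closure). The triflate S–O bond may be cleaved by base before oxidative addition, insertion at the doubly ortho-substituted C8a may be slow, or beta-hydride elimination from the palladium alkoxide may oxidise the C2 carbinol and reduce the arene. The fallback closes ring C at the other bond of O1, by Mitsunobu displacement at C2 with inversion, and therefore needs the opposite aldol configuration. It sets out from phenol 4 and aldehyde 9 and comes back at flavanone 15. Phenol 4 is silylated with TBSOTf and 2,6-lutidine in CH2Cl2 to give 1-[2-(tert-butyldimethylsilyloxy)-4,6-bis(methoxymethoxy)-3-(3-methylbut-2-enyl)phenyl]ethanone F1. Its boron enolate, made with (−)-Ipc2BCl and Et3N, is added to 9 to give (3R)-1-[2-(tert-butyldimethylsilyloxy)-4,6-bis(methoxymethoxy)-3-(3-methylbut-2-enyl)phenyl]-3-hydroxy-3-[4-methoxy-3-(3-methylbut-3-enyl)phenyl]propan-1-one F2. TBAF buffered with AcOH in THF at 0 °C frees the phenol to give (3R)-3-hydroxy-1-[2-hydroxy-4,6-bis(methoxymethoxy)-3-(3-methylbut-2-enyl)phenyl]-3-[4-methoxy-3-(3-methylbut-3-enyl)phenyl]propan-1-one F3. PPh3 and DIAD in THF at 0 °C then let the phenol oxygen displace the activated benzylic hydroxyl in an SN2 closure with inversion, giving the (2S)-flavanone 15, from which step 9 follows.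

Step 5 (aldol). Enantioface selectivity of methyl ketone enol diisopinocampheylborinates may be insufficient for a single-enantiomer target, enolisation of the crowded ketone may be slow, and unconsumed chloroborane may reduce 9. The fallback sets the same carbinol by asymmetric conjugate borylation of a chalcone, setting out from phenol 4 and aldehyde 9 and coming back at aldol 12. Claisen–Schmidt condensation of 4 with 9 (KOH, EtOH, rt) gives (E)-1-[2-hydroxy-4,6-bis(methoxymethoxy)-3-(3-methylbut-2-enyl)phenyl]-3-[4-methoxy-3-(3-methylbut-3-enyl)phenyl]prop-2-en-1-one F4. Triflation as in step 3 gives the chalcone triflate 3,5-bis(methoxymethoxy)-2-[(E)-3-[4-methoxy-3-(3-methylbut-3-enyl)phenyl]prop-2-enoyl]-6-(3-methylbut-2-enyl)phenyl trifluoromethanesulfonate F5. Copper-catalysed conjugate borylation (CuCl, NaOtBu, B2pin2, MeOH, THF, rt) is run with a Josiphos-type ferrocene diphosphine, (C5H5)Fe[C5H3(PPh2)CH(CH3)P(C6H11)2]. The ligand enantiomer is chosen on the parent chalcone to deliver boron to the face that leads to the S product, and the reaction gives the (3S)-3-(4,4,5,5-tetramethyl-1,3,2-dioxaborolan-2-yl) ketone F6. Oxidation of the C–B bond with NaBO3·4H2O in THF/H2O proceeds with retention and returns aldol 12. If either route leaves a minor enantiomer, it would be removed at diol 13 by recrystallisation or chiral chromatography.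

Step 6 (reduction). The ketone is twisted out of the arene plane and shielded on both faces by the ortho triflate and methoxymethoxy groups, so internal delivery from the weak triacetoxyborohydride may stall. The fallback switches to external delivery of a stronger hydride onto a boron chelate (Narasaka–Prasad reduction), accepting the other C4 epimer because C4 is oxidised later. It sets out from aldol 12 and comes back at flavanone 15. Treatment of 12 with Et2BOMe and NaBH4 in THF/MeOH at −78 °C gives the syn diol 2-[(1R,3S)-1,3-dihydroxy-3-[4-methoxy-3-(3-methylbut-3-enyl)phenyl]propyl]-3,5-bis(methoxymethoxy)-6-(3-methylbut-2-enyl)phenyl trifluoromethanesulfonate F7. Cyclisation under the conditions of step 7 gives (2S,4R)-2-[4-methoxy-3-(3-methylbut-3-enyl)phenyl]-5,7-bis(methoxymethoxy)-8-(3-methylbut-2-enyl)chroman-4-ol F8. Oxidation under the conditions of step 8 returns flavanone 15.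

**Further compounds**

F1 | step 7 | 1-[2-(tert-butyldimethylsilyloxy)-4,6-bis(methoxymethoxy)-3-(3-methylbut-2-enyl)phenyl]ethanone | CC(=O)c1c(O[Si](C)(C)C(C)(C)C)c(CC=C(C)C)c(OCOC)cc1OCOC
F2 | step 7 | (3R)-1-[2-(tert-butyldimethylsilyloxy)-4,6-bis(methoxymethoxy)-3-(3-methylbut-2-enyl)phenyl]-3-hydroxy-3-[4-methoxy-3-(3-methylbut-3-enyl)phenyl]propan-1-one | O=C(C[C@H](c1ccc(OC)c(CCC(C)=C)c1)O)c1c(O[Si](C)(C)C(C)(C)C)c(CC=C(C)C)c(OCOC)cc1OCOC
F3 | step 7 | (3R)-3-hydroxy-1-[2-hydroxy-4,6-bis(methoxymethoxy)-3-(3-methylbut-2-enyl)phenyl]-3-[4-methoxy-3-(3-methylbut-3-enyl)phenyl]propan-1-one | O=C(C[C@H](c1ccc(OC)c(CCC(C)=C)c1)O)c1c(O)c(CC=C(C)C)c(OCOC)cc1OCOC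
F4 | step 5 | (E)-1-[2-hydroxy-4,6-bis(methoxymethoxy)-3-(3-methylbut-2-enyl)phenyl]-3-[4-methoxy-3-(3-methylbut-3-enyl)phenyl]prop-2-en-1-one | O=C(/C=C/c1ccc(OC)c(CCC(C)=C)c1)c1c(O)c(CC=C(C)C)c(OCOC)cc1OCOC
F5 | step 5 | 3,5-bis(methoxymethoxy)-2-[(E)-3-[4-methoxy-3-(3-methylbut-3-enyl)phenyl]prop-2-enoyl]-6-(3-methylbut-2-enyl)phenyl trifluoromethanesulfonate | O=C(/C=C/c1ccc(OC)c(CCC(C)=C)c1)c1c(OS(=O)(=O)C(F)(F)F)c(CC=C(C)C)c(OCOC)cc1OCOC
F6 | step 5 | 3,5-bis(methoxymethoxy)-2-[(3S)-3-[4-methoxy-3-(3-methylbut-3-enyl)phenyl]-3-(4,4,5,5-tetramethyl-1,3,2-dioxaborolan-2-yl)propanoyl]-6-(3-methylbut-2-enyl)phenyl trifluoromethanesulfonate | O=C(C[C@@H](c1ccc(OC)c(CCC(C)=C)c1)B1OC(C)(C)C(C)(C)O1)c1c(OS(=O)(=O)C(F)(F)F)c(CC=C(C)C)c(OCOC)cc1OCOC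
F7 | step 6 | 2-[(1R,3S)-1,3-dihydroxy-3-[4-methoxy-3-(3-methylbut-3-enyl)phenyl]propyl]-3,5-bis(methoxymethoxy)-6-(3-methylbut-2-enyl)phenyl trifluoromethanesulfonate | O[C@H](C[C@@H](c1ccc(OC)c(CCC(C)=C)c1)O)c1c(OS(=O)(=O)C(F)(F)F)c(CC=C(C)C)c(OCOC)cc1OCOC
F8 | step 6 | (2S,4R)-2-[4-methoxy-3-(3-methylbut-3-enyl)phenyl]-5,7-bis(methoxymethoxy)-8-(3-methylbut-2-enyl)chroman-4-ol | O[C@@H]1C[C@@H](c2ccc(OC)c(CCC(C)=C)c2)Oc2c(CC=C(C)C)c(OCOC)cc(OCOC)c12
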